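## The problem

Compound 23 is made of two trans-2,3-diaryl-2,3-dihydrobenzofurans joined by a single bond from C3 of the formyl-bearing unit (O1, C2, C3, ring A = C3a to C7a, CHO at C5) to C4' of the second unit (O1', C2', C3', central ring = C3a' to C7a'). The central ring is therefore a resorcinol-derived benzene with four substituents (C3 at C4', C3' at C3a', O1' at C7a', OH at C6'), and the bond C3–C4', which lies next to the substituted C3a', is the most crowded bond of the molecule. There are four stereocentres, all R (2R,3R,2'R,3'R), arranged trans within each heterocycle. Within one ring a single centre suffices, because a group entering at C3 or C3' is directed anti to the aryl group on C2 or C2' and trans is also the more stable arrangement; between the rings the central arene allows no such relay, so each ring needs its own source of absolute configuration. The fragile parts are the five phenols, the aryl aldehyde and the two benzylic C2–O bonds para to an oxygenated aryl ring, which ionise under acid and open to quinone methides under base once the phenol is free. Robust phenol ethers are therefore kept until the last step and the aldehyde is carried in latent form. The feature that opens the route is that the sequence aryl–C2–O1–C7a–C3a of the formyl-bearing ring is the sequence aryl–C2–O1–C8a–C4a of a flavanone: moving the ring A carbon from the flavanone carbonyl carbon to its neighbour creates bond C3–C3a, contracts the six-membered ring to the five-membered one and leaves the former carbonyl carbon on C3 as a carboxyl group, exactly where the target carries an aryl group. The same pattern recurs in the second ring, with the central ring in the role of ring A.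

## Retrosynthesis

Target 23 is first relieved of its sensitive groups: the five O–H bonds are traced to the O–CH3 bonds of aldehyde 22, and the C5–CHO bond to the C5–Br bond of 21. Methyl ethers are preferred to benzyl or acetal-type groups because they alone pass the acidic and Lewis-acidic steps planned for the two ring syntheses. A bromide is preferred to a masked aldehyde because it is inert to those steps and is present in a commercial chromone. 21 has the whole skeleton and all four stereocentres but no group that needs care. The forward steps are halogen–lithium exchange with formylation and a final Lewis-acid demethylation.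

In 21 the bond between C3' and the 3,5-dimethoxyphenyl ring is cut, which leads to acid 19 and arylzinc reagent 9; the coupling runs through redox-active ester 20. The neighbouring cuts, C2'–C3' or O1'–C2', would require the second heterocycle to be closed with absolute control beside a large substituent. The chosen cut leaves the heterocycle intact and exchanges an aryl group for a carboxyl group. The configuration of that carboxyl carbon does not matter, since the coupling passes through the planar C3' radical. The forward reaction must capture this radical anti to the C2' anisyl group.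

Acid 19 comes from ester 18. In 18 the bond C3'–C3a' is cut and the central-ring carbon is reattached to the ester carbon. This is the retro form of the oxidative aryl shift and gives flavanone 16 (by way of enol ether 17). The precursor has one stereocentre fewer in this ring, and the remaining one (C2') is open to catalytic control. The forward step needs the electron-rich central-ring carbon to migrate in preference to the anisyl group.

Flavanone 16 is cut at the C2'–anisyl bond to chromone 15 and boronic acid 2. Chromone 15 is opened at O1'–C2' and loses that carbon, giving hydroxy ketone 13 (through enaminone 14). 13 is traced to its methyl ether 12, and the aryl–acetyl bond of 12 is cut to give 11. Conjugate addition is chosen for C2' because it is catalyst-controlled and takes place far from the stereocentres already present. The 3,5-dimethoxyphenyl ring of 11 has two equivalent positions ortho to C3, so the acylation has only to avoid the position between the methoxy groups. The acetyl group then marks the one methoxy group that is to become O1'. 11 contains a single heterocycle and two stereocentres.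

In 11 the bond C3–C4', the link between the two halves of the target, is cut to acid 7 and the same arylzinc reagent 9, with redox-active ester 10 as the activated form of 7. Making this crowded bond at this point, with an unhindered symmetrical arylzinc reagent, is preferred to a late union with a complete second dihydrofuran, which would need an ortho-branched aryl metal. The forward reaction must place the aryl group trans to the C2 anisyl group and must leave the ring A bromide alone.

Arylzinc reagent 9 is traced to commercial 1-bromo-3,5-dimethoxybenzene 8 by cutting the C–Zn bond. It is made once, as a stock solution, because both arylations draw on it.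

Acid 7 derives from ester 6, the product of the key step. Cutting C3–C3a and rejoining C3a to the ester carbon gives the (2R)-flavanone 3 (via enol ether 5). Two stereocentres become one, and the dihydrofuran becomes a chromanone that is one step from commerce. The forward reaction must shift the ring A carbon and not the anisyl group, and must leave C2 untouched.

Flavanone 3 is cut at the C2–anisyl bond to 6-bromochromone 1 and boronic acid 2; orthoformate 4 supplies the ester methoxy group in the key step. The forward reaction is an enantioselective palladium-catalysed conjugate addition that must tolerate the aryl bromide.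

## Roads not taken

Alternative 1: The cut removes both carbon–carbon bonds that the central ring makes to its neighbours, C3–C4' and C3'–C3a', in one aryne insertion.
- Forward key step: CsF would release the aryne from silyl triflate A3. The enolate carbon of keto ester A2 adds at the aryne carbon remote from the methoxy-flanked one. The aryl anion then attacks the ketone, and fragmentation transfers the 3,5-dimethoxybenzoyl group to give A1.
- Merits: one step assembles the 1,2,3,5-substituted central ring with the carbons for C3 and C3' in place. Its regiochemistry is dictated by the flanking methoxy group, not by electrophilic substitution on a crowded ring. In this respect it is cleaner than step 6 of the chosen route, which relies on the innate para-to-methoxy preference; the chosen plan sets against this the symmetry of the ring in 11 and a fallback.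
- Weak points: A1 has neither heterocycle nor any stereocentre. The methylene still has to take ring A and the C2 unit, the hindered diaryl ketone has to become the C3'/C2' pair, and one of two methoxy groups has to be unmasked for O1'. All four stereocentres would then be set on an intermediate in which no centre governs the distant ring.
- Comparison: the alternative is more convergent at the outset but defers every stereochemical problem. The chosen route fixes the absolute configuration of each ring by one catalytic reaction type and lets that centre direct its neighbour.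

Alternative 2: The cut is made in the second dihydrofuran at C2'–C3' and O1'–C2'.
- Forward key step: Cs2CO3 would expel toluenesulfinate from phenol sulfone A5 to give the ortho-quinone methide and would form the ylide of the C2-symmetric (4-methoxybenzyl)sulfonium salt A6 (or of its enantiomer, whichever leads to the 2'R,3'R series). The ylide carbon adds at C3' and the phenoxide displaces the sulfide at C2', giving A4.
- Merits: both stereocentres and the ring of the second unit arise in one convergent step, trans, and the bromide at C4' is a defined handle. The path to A4 is shorter than the seven steps (steps 6 to 12) that the chosen route spends on this ring, and the longest linear sequence would be shorter.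
- Weak points: the enantioselectivity rests on the stoichiometric chiral sulfide carried by A6, facing a quinone methide whose exocyclic carbon is flanked by bromine. The union with the formyl-bearing ring would have to form C3–C4' from the ortho-branched aryl metal derived from A4, the bulkiest possible partner for the most crowded bond.
- Comparison: if that late coupling worked, this road would be the shorter one. The chosen plan sets against it that C3–C4' is made with the unhindered arylzinc 9, and that one asymmetric method serves both rings.

Alternative 3: The cut is C2–C3 of the formyl-bearing ring.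
- Forward key step: Rh2(R-PTAD)4 or its mirror-image catalyst would decompose diazo compound A8. The donor–donor carbene inserts into the benzylic C–H bond of the 4-methoxybenzyl ether and closes the ring with both centres, giving A7.
- Merits: both stereocentres come from an achiral precursor in one catalytic step. The C3–aryl bond exists before the ring is closed, so no radical coupling is needed there. The bromide on the resorcinol ring enters with defined position. For the first ring this road is as short as the chosen one or shorter.
- Weak points: A7 is cis, so C2 must afterwards be inverted by acid-induced opening and reclosure, which would also remove the dioxolane. The diazo carbon of A8 is flanked by ortho substituents on both aryl rings, so its preparation by condensation with hydrazine and oxidation would be slow. The second ring would still have to be built from the aryl bromide of A7, where the usual lithiation, aldehyde addition and cyclisation sequence offers no absolute control at C3'.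
- Comparison: the chosen plan gives the trans ring directly, and its stereochemical logic transfers unchanged to the second ring.

Key step: step 2

Assumption: the 2R sense of the palladium-catalysed conjugate addition is assigned to the (S)-configured ligand (S)-4-tert-butyl-2-(pyridin-2-yl)-4,5-dihydrooxazole, (S)-t-BuPyOx, by analogy with cyclic enones; should the opposite sense be found, the equally accessible (R)-ligand is used in steps 1 and 9.

## Route

Step 1
Reactants: 1 6-bromochromone (6-bromo-4H-chromen-4-one); 2 (4-methoxyphenyl)boronic acid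
Product: 3 (2R)-6-bromo-2-(4-methoxyphenyl)chroman-4-one
Conditions: Pd(OCOCF3)2 (5 mol %), (S)-t-BuPyOx (6 mol %), NH4PF6 (30 mol %), H2O (5 equiv), ClCH2CH2Cl, 60 °C
Reagents that add atoms: none
Why: Asymmetric conjugate addition of an arylboronic acid to a chromone: the cationic divalent palladium complex transmetalates, the aryl–palladium species inserts the C2=C3 bond on the enantioface chosen by the pyridine-oxazoline ligand (C2 becomes R), and water protonates the palladium enolate. No zerovalent palladium lies on the cycle, so the aryl bromide should not react.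

Step 2
Reactants: 3 (2R)-6-bromo-2-(4-methoxyphenyl)chroman-4-one; 4 trimethyl orthoformate
Product: 6 methyl (2R,3R)-5-bromo-2-(4-methoxyphenyl)-2,3-dihydrobenzofuran-3-carboxylate, via enol ether 5 (not isolated)
Conditions: HC(OMe)3 (solvent), conc. H2SO4 (cat.), rt, 1 h; then PhI(OAc)2 (1.2 equiv), rt
Reagents that add atoms: none
Why: In acidic orthoformate the ketone is converted into its dimethyl ketal and enol ether 5, whose C3 attacks the trivalent iodine of PhI(OAc)2 on the face anti to the pseudo-equatorial anisyl group at C2, and methanol adds to the resulting oxocarbenium ion to give the 3-iodanyl dimethyl ketal. The ring A carbon then shifts from the ketal carbon to C3 through a bridged, phenonium-like transition state while iodobenzene leaves, and the dimethoxycarbenium ion that remains loses a methyl group to give the methyl ester. The closest known reaction type is the oxidative ring contraction of flavanones to methyl trans-2-aryl-2,3-dihydrobenzofuran-3-carboxylates with PhI(OAc)2/H2SO4 or Tl(NO3)3 in trimethyl orthoformate, which has been applied to optically active flavanones. The five-membered ring is not closed by a cyclisation but arises by contraction of the pyranone, the new bond C3–C3a being formed by a 1,2-aryl shift. The new stereocentre C3 is controlled by C2: the iodane enters anti to the anisyl group and the shift inverts C3, which places the ester trans (3R); the same isomer is favoured at equilibrium through the ester enol, and this centre is in any case erased in step 5. The step needs migration of the ring A carbon to win over the shift of the C2 anisyl group (isoflavone) and over elimination (flavone); this is secured by complete ketalisation before the oxidant is added, since two methoxy groups stabilise the cation left behind by ring A migration, by the equatorial iodane, which has the C4–C4a bond and not the C2–aryl bond antiperiplanar to it, and by the ring oxygen ortho to the migrating carbon. C2 takes no part and should keep the configuration set in step 1.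

Step 3
Reactants: 6 methyl (2R,3R)-5-bromo-2-(4-methoxyphenyl)-2,3-dihydrobenzofuran-3-carboxylate
Product: 7 (2R,3R)-5-bromo-2-(4-methoxyphenyl)-2,3-dihydrobenzofuran-3-carboxylic acid
Conditions: Me3SnOH (5 equiv), ClCH2CH2Cl, 80 °C; then 1 M HCl
Reagents that add atoms: trimethyltin hydroxide, C[Sn](C)(C)O
Why: Neutral ester hydrolysis with Me3SnOH delivers hydroxide to the tin-activated carbonyl group without forming the ester enolate. The E1cB opening of the dihydrofuran (loss of the ring phenoxide from C2) that threatens under aqueous alkali is thereby avoided, and C2 is untouched.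

Step 4
Reactants: 8 1-bromo-3,5-dimethoxybenzene
Product: 9 (3,5-dimethoxyphenyl)zinc chloride
Conditions: Mg turnings, LiCl, THF, rt; then ZnCl2 (1.0 equiv, THF), 0 °C → rt; stock solution titrated with I2 and kept under argon for steps 5 and 12
Reagents that add atoms: zinc chloride, Cl[Zn]Cl
Why: LiCl-assisted insertion of magnesium into the aryl bromide gives the Grignard reagent, and transmetalation with ZnCl2 gives the arylzinc chloride. Both are standard operations on a simple anisole-type bromide, and the solution keeps under argon, so one batch serves both arylations.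

Step 5
Reactants: 7 (2R,3R)-5-bromo-2-(4-methoxyphenyl)-2,3-dihydrobenzofuran-3-carboxylic acid; 9 (3,5-dimethoxyphenyl)zinc chloride
Product: 11 (2R,3R)-5-bromo-3-(3,5-dimethoxyphenyl)-2-(4-methoxyphenyl)-2,3-dihydrobenzofuran, via phthalimide ester 10 (not isolated)
Conditions: 7, N-hydroxyphthalimide, DIC, DMAP (cat.), CH2Cl2, rt (to 10, used crude); then Fe(acac)3 (10 mol %), dppBz (12 mol %), 9 (2 equiv), THF/toluene, rt
Reagents that add atoms: none
Why: Decarboxylative Negishi-type arylation of a redox-active ester: electron transfer from the low-valent iron–aryl species, formed from Fe(acac)3, 1,2-bis(diphenylphosphino)benzene (dppBz) and 9, fragments 10 to CO2, phthalimide anion and the benzylic C3 radical, which is captured by the aryl–iron species and coupled. The planar radical is approached anti to the C2 anisyl group, so C3 is set trans (3R) by C2 alone. Fe(acac)3/dppBz is chosen over NiCl2·glyme/4,4'-di-tert-butyl-2,2'-bipyridine because it should not insert into the aryl bromide of ring A.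

Step 6
Reactants: 11 (2R,3R)-5-bromo-3-(3,5-dimethoxyphenyl)-2-(4-methoxyphenyl)-2,3-dihydrobenzofuran
Product: 12 1-{2-[(2R,3R)-5-bromo-2-(4-methoxyphenyl)-2,3-dihydrobenzofuran-3-yl]-4,6-dimethoxyphenyl}ethan-1-one
Conditions: AcCl (1.2 equiv), SnCl4 (1.2 equiv), CH2Cl2, −40 → 0 °C
Reagents that add atoms: acetyl chloride, CC(=O)Cl
Why: Friedel–Crafts acylation: the 3,5-dimethoxyphenyl ring is by far the most nucleophilic arene (ring A is deactivated by bromine, the anisyl ring has one donor only), and its two equivalent positions ortho to C3, each para to one methoxy group, are the usual site of attack in 5-alkylresorcinol dimethyl ethers. A reversible Lewis-acid opening of the C2–O1 bond would reclose trans, because C3 is now configurationally fixed.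

Step 7
Reactants: 12 1-{2-[(2R,3R)-5-bromo-2-(4-methoxyphenyl)-2,3-dihydrobenzofuran-3-yl]-4,6-dimethoxyphenyl}ethan-1-one
Product: 13 1-{2-[(2R,3R)-5-bromo-2-(4-methoxyphenyl)-2,3-dihydrobenzofuran-3-yl]-6-hydroxy-4-methoxyphenyl}ethan-1-one
Conditions: BCl3 (1.5 equiv), CH2Cl2, −78 → 0 °C; aq. NaHCO3
Reagents that add atoms: none
Why: Chelation-controlled demethylation: BCl3 binds the ketone oxygen and the only methoxy group ortho to it in a six-membered chelate, and chloride removes that methyl group while the three other aryl methyl ethers remain. This differentiates the two oxygens of the formerly symmetric ring and frees the future O1'.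

Step 8
Reactants: 13 1-{2-[(2R,3R)-5-bromo-2-(4-methoxyphenyl)-2,3-dihydrobenzofuran-3-yl]-6-hydroxy-4-methoxyphenyl}ethan-1-one
Product: 15 5-[(2R,3R)-5-bromo-2-(4-methoxyphenyl)-2,3-dihydrobenzofuran-3-yl]-7-methoxy-4H-chromen-4-one, via enaminone 14 (not isolated)
Conditions: Me2NCH(OMe)2 (3 equiv), toluene, 100 °C; then conc. HCl, CH2Cl2, rt
Reagents that add atoms: N,N-dimethylformamide dimethyl acetal, COC(OC)N(C)C
Why: Enaminone synthesis of chromones: the acetyl methyl group condenses with the amide acetal to the β-dimethylamino enone 14, and under acid the ortho phenol adds to the enaminone carbon and dimethylamine is lost, which closes the pyranone.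

Step 9
Reactants: 15 5-[(2R,3R)-5-bromo-2-(4-methoxyphenyl)-2,3-dihydrobenzofuran-3-yl]-7-methoxy-4H-chromen-4-one; 2 (4-methoxyphenyl)boronic acid
Product: 16 (2R)-5-[(2R,3R)-5-bromo-2-(4-methoxyphenyl)-2,3-dihydrobenzofuran-3-yl]-7-methoxy-2-(4-methoxyphenyl)chroman-4-one
Conditions: Pd(OCOCF3)2 (5 mol %), (S)-t-BuPyOx (6 mol %), NH4PF6 (30 mol %), H2O (5 equiv), ClCH2CH2Cl, 60 °C
Reagents that add atoms: none
Why: The same asymmetric conjugate addition as in step 1. The reacting C2=C3 bond is remote from the existing stereocentres, so the ligand is expected to set the new centre (the future C2') as R regardless of the dihydrofuran already present, and the aryl bromide is again inert to divalent palladium.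

Step 10
Reactants: 16 (2R)-5-[(2R,3R)-5-bromo-2-(4-methoxyphenyl)-2,3-dihydrobenzofuran-3-yl]-7-methoxy-2-(4-methoxyphenyl)chroman-4-one; 4 trimethyl orthoformate
Product: 18 methyl (2R,3R)-4-[(2R,3R)-5-bromo-2-(4-methoxyphenyl)-2,3-dihydrobenzofuran-3-yl]-6-methoxy-2-(4-methoxyphenyl)-2,3-dihydrobenzofuran-3-carboxylate, via enol ether 17 (not isolated)
Conditions: HC(OMe)3 (solvent), conc. H2SO4 (cat.), rt, 1 h; then PhI(OAc)2 (1.2 equiv), rt
Reagents that add atoms: none
Why: Second use of the oxidative 1,2-aryl shift of flavanones (the reaction type of step 2): the central-ring carbon, activated by the ortho ring oxygen and the para methoxy group, migrates from the ketal carbon to the iodane-bearing carbon, forming C3'–C3a' and the second dihydrofuran. The ester emerges trans to the C2' anisyl group (iodane anti to anisyl, shift with inversion) and C2' is not involved.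

Step 11
Reactants: 18 methyl (2R,3R)-4-[(2R,3R)-5-bromo-2-(4-methoxyphenyl)-2,3-dihydrobenzofuran-3-yl]-6-methoxy-2-(4-methoxyphenyl)-2,3-dihydrobenzofuran-3-carboxylate
Product: 19 (2R,3R)-4-[(2R,3R)-5-bromo-2-(4-methoxyphenyl)-2,3-dihydrobenzofuran-3-yl]-6-methoxy-2-(4-methoxyphenyl)-2,3-dihydrobenzofuran-3-carboxylic acid
Conditions: Me3SnOH (8 equiv), ClCH2CH2Cl, 80 °C; then 1 M HCl
Reagents that add atoms: trimethyltin hydroxide, C[Sn](C)(C)O
Why: Neutral tin-mediated ester hydrolysis as in step 3; no enolate is formed, so neither heterocycle should open and no centre other than the irrelevant C3' could be affected.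

Step 12
Reactants: 19 (2R,3R)-4-[(2R,3R)-5-bromo-2-(4-methoxyphenyl)-2,3-dihydrobenzofuran-3-yl]-6-methoxy-2-(4-methoxyphenyl)-2,3-dihydrobenzofuran-3-carboxylic acid; 9 (3,5-dimethoxyphenyl)zinc chloride
Product: 21 (2R,3R)-4-[(2R,3R)-5-bromo-2-(4-methoxyphenyl)-2,3-dihydrobenzofuran-3-yl]-3-(3,5-dimethoxyphenyl)-6-methoxy-2-(4-methoxyphenyl)-2,3-dihydrobenzofuran, via phthalimide ester 20 (not isolated)
Conditions: 19, N-hydroxyphthalimide, DIC, DMAP (cat.), CH2Cl2, rt (to 20, used crude); then Fe(acac)3 (20 mol %), dppBz (24 mol %), 9 (3 equiv), THF/toluene, rt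
Reagents that add atoms: none
Why: The same iron-catalysed decarboxylative arylation of a redox-active ester as in step 5. The C3' radical is captured anti to the C2' anisyl group, which sets C3' trans (3'R), and the ring A bromide should again survive.

Step 13
Reactants: 21 (2R,3R)-4-[(2R,3R)-5-bromo-2-(4-methoxyphenyl)-2,3-dihydrobenzofuran-3-yl]-3-(3,5-dimethoxyphenyl)-6-methoxy-2-(4-methoxyphenyl)-2,3-dihydrobenzofuran
Product: 22 (2R,3R)-3-[(2R,3R)-3-(3,5-dimethoxyphenyl)-6-methoxy-2-(4-methoxyphenyl)-2,3-dihydrobenzofuran-4-yl]-2-(4-methoxyphenyl)-2,3-dihydrobenzofuran-5-carbaldehyde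
Conditions: n-BuLi (1.1 equiv), THF, −78 °C; DMF (3 equiv), −78 → 0 °C; 1 M HCl
Reagents that add atoms: N,N-dimethylformamide, CN(C)C=O
Why: Bromine–lithium exchange at −78 °C is faster than deprotonation of the benzylic positions, and the aryllithium is formylated by DMF (Bouveault aldehyde synthesis). The substrate has no other electrophilic or acidic group.

Step 14
Reactants: 22 (2R,3R)-3-[(2R,3R)-3-(3,5-dimethoxyphenyl)-6-methoxy-2-(4-methoxyphenyl)-2,3-dihydrobenzofuran-4-yl]-2-(4-methoxyphenyl)-2,3-dihydrobenzofuran-5-carbaldehyde
Product: 23 (2R,3R)-3-[(2R,3R)-3-(3,5-dihydroxyphenyl)-6-hydroxy-2-(4-hydroxyphenyl)-2,3-dihydrobenzofuran-4-yl]-2-(4-hydroxyphenyl)-2,3-dihydrobenzofuran-5-carbaldehyde (CNP0318276.1)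
Conditions: BBr3 (12 equiv), CH2Cl2, −78 → 0 °C; then MeOH, aq. NaHCO3
Reagents that add atoms: none
Why: Lewis-acid cleavage of the five aryl methyl ethers with BBr3. The aldehyde is only coordinated (a dibromomethyl derivative would be hydrolysed on work-up), and a C2–O bond that opens should reclose trans under control of the configurationally stable C3 and C3' centres.

## Compound list

1 | 6-bromochromone (6-bromo-4H-chromen-4-one) | O=C1C=COc2ccc(Br)cc12 | starting material
2 | (4-methoxyphenyl)boronic acid | COc1ccc(cc1)B(O)O | starting material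
3 | (2R)-6-bromo-2-(4-methoxyphenyl)chroman-4-one | O=C1C[C@H](c2ccc(OC)cc2)Oc2ccc(Br)cc21 | intermediate
4 | trimethyl orthoformate | COC(OC)OC | starting material
5 | (2R)-6-bromo-4-methoxy-2-(4-methoxyphenyl)-2H-chromene | COC1=C[C@H](c2ccc(OC)cc2)Oc2ccc(Br)cc21 | intermediate
6 | methyl (2R,3R)-5-bromo-2-(4-methoxyphenyl)-2,3-dihydrobenzofuran-3-carboxylate | Brc1ccc2c(c1)[C@@H](C(=O)OC)[C@H](c1ccc(OC)cc1)O2 | intermediate
7 | (2R,3R)-5-bromo-2-(4-methoxyphenyl)-2,3-dihydrobenzofuran-3-carboxylic acid | Brc1ccc2c(c1)[C@@H](C(=O)O)[C@H](c1ccc(OC)cc1)O2 | intermediate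
8 | 1-bromo-3,5-dimethoxybenzene | COc1cc(Br)cc(OC)c1 | starting material
9 | (3,5-dimethoxyphenyl)zinc chloride | COc1cc([Zn]Cl)cc(OC)c1 | intermediate
10 | 1,3-dioxoisoindolin-2-yl (2R,3R)-5-bromo-2-(4-methoxyphenyl)-2,3-dihydrobenzofuran-3-carboxylate | Brc1ccc2c(c1)[C@@H](C(=O)ON1C(=O)c3ccccc3C1=O)[C@H](c1ccc(OC)cc1)O2 | intermediate
11 | (2R,3R)-5-bromo-3-(3,5-dimethoxyphenyl)-2-(4-methoxyphenyl)-2,3-dihydrobenzofuran | Brc1ccc2c(c1)[C@@H](c1cc(OC)cc(OC)c1)[C@H](c1ccc(OC)cc1)O2 | intermediate
12 | 1-{2-[(2R,3R)-5-bromo-2-(4-methoxyphenyl)-2,3-dihydrobenzofuran-3-yl]-4,6-dimethoxyphenyl}ethan-1-one | Brc1ccc2c(c1)[C@@H](c1cc(OC)cc(OC)c1C(C)=O)[C@H](c1ccc(OC)cc1)O2 | intermediate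
13 | 1-{2-[(2R,3R)-5-bromo-2-(4-methoxyphenyl)-2,3-dihydrobenzofuran-3-yl]-6-hydroxy-4-methoxyphenyl}ethan-1-one | Brc1ccc2c(c1)[C@@H](c1cc(OC)cc(O)c1C(C)=O)[C@H](c1ccc(OC)cc1)O2 | intermediate
14 | (E)-1-{2-[(2R,3R)-5-bromo-2-(4-methoxyphenyl)-2,3-dihydrobenzofuran-3-yl]-6-hydroxy-4-methoxyphenyl}-3-(dimethylamino)prop-2-en-1-one | Brc1ccc2c(c1)[C@@H](c1cc(OC)cc(O)c1C(=O)/C=C/N(C)C)[C@H](c1ccc(OC)cc1)O2 | intermediate
15 | 5-[(2R,3R)-5-bromo-2-(4-methoxyphenyl)-2,3-dihydrobenzofuran-3-yl]-7-methoxy-4H-chromen-4-one | Brc1ccc2c(c1)[C@@H](c1cc(OC)cc3OC=CC(=O)c13)[C@H](c1ccc(OC)cc1)O2 | intermediate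
16 | (2R)-5-[(2R,3R)-5-bromo-2-(4-methoxyphenyl)-2,3-dihydrobenzofuran-3-yl]-7-methoxy-2-(4-methoxyphenyl)chroman-4-one | Brc1ccc2c(c1)[C@@H](c1cc(OC)cc3O[C@@H](c4ccc(OC)cc4)CC(=O)c13)[C@H](c1ccc(OC)cc1)O2 | intermediate
17 | (2R)-5-[(2R,3R)-5-bromo-2-(4-methoxyphenyl)-2,3-dihydrobenzofuran-3-yl]-4,7-dimethoxy-2-(4-methoxyphenyl)-2H-chromene | Brc1ccc2c(c1)[C@@H](c1cc(OC)cc3O[C@@H](c4ccc(OC)cc4)C=C(OC)c13)[C@H](c1ccc(OC)cc1)O2 | intermediate
18 | methyl (2R,3R)-4-[(2R,3R)-5-bromo-2-(4-methoxyphenyl)-2,3-dihydrobenzofuran-3-yl]-6-methoxy-2-(4-methoxyphenyl)-2,3-dihydrobenzofuran-3-carboxylate | Brc1ccc2c(c1)[C@@H](c1cc(OC)cc3c1[C@@H](C(=O)OC)[C@H](c1ccc(OC)cc1)O3)[C@H](c1ccc(OC)cc1)O2 | intermediate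
19 | (2R,3R)-4-[(2R,3R)-5-bromo-2-(4-methoxyphenyl)-2,3-dihydrobenzofuran-3-yl]-6-methoxy-2-(4-methoxyphenyl)-2,3-dihydrobenzofuran-3-carboxylic acid | Brc1ccc2c(c1)[C@@H](c1cc(OC)cc3c1[C@@H](C(=O)O)[C@H](c1ccc(OC)cc1)O3)[C@H](c1ccc(OC)cc1)O2 | intermediate
20 | 1,3-dioxoisoindolin-2-yl (2R,3R)-4-[(2R,3R)-5-bromo-2-(4-methoxyphenyl)-2,3-dihydrobenzofuran-3-yl]-6-methoxy-2-(4-methoxyphenyl)-2,3-dihydrobenzofuran-3-carboxylate | Brc1ccc2c(c1)[C@@H](c1cc(OC)cc3c1[C@@H](C(=O)ON1C(=O)c4ccccc4C1=O)[C@H](c1ccc(OC)cc1)O3)[C@H](c1ccc(OC)cc1)O2 | intermediate
21 | (2R,3R)-4-[(2R,3R)-5-bromo-2-(4-methoxyphenyl)-2,3-dihydrobenzofuran-3-yl]-3-(3,5-dimethoxyphenyl)-6-methoxy-2-(4-methoxyphenyl)-2,3-dihydrobenzofuran | Brc1ccc2c(c1)[C@@H](c1cc(OC)cc3c1[C@@H](c1cc(OC)cc(OC)c1)[C@H](c1ccc(OC)cc1)O3)[C@H](c1ccc(OC)cc1)O2 | intermediate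
22 | (2R,3R)-3-[(2R,3R)-3-(3,5-dimethoxyphenyl)-6-methoxy-2-(4-methoxyphenyl)-2,3-dihydrobenzofuran-4-yl]-2-(4-methoxyphenyl)-2,3-dihydrobenzofuran-5-carbaldehyde | O=Cc1ccc2c(c1)[C@@H](c1cc(OC)cc3c1[C@@H](c1cc(OC)cc(OC)c1)[C@H](c1ccc(OC)cc1)O3)[C@H](c1ccc(OC)cc1)O2 | intermediate
23 | (2R,3R)-3-[(2R,3R)-3-(3,5-dihydroxyphenyl)-6-hydroxy-2-(4-hydroxyphenyl)-2,3-dihydrobenzofuran-4-yl]-2-(4-hydroxyphenyl)-2,3-dihydrobenzofuran-5-carbaldehyde | O=Cc1ccc2c(c1)[C@@H](c1cc(O)cc3c1[C@@H](c1cc(O)cc(O)c1)[C@H](c1ccc(O)cc1)O3)[C@H](c1ccc(O)cc1)O2 | target

## Step count and least certain steps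

Total: 14 steps. Longest linear sequence: 13 steps from 1 to 23 (steps 1 to 3 and 5 to 14); step 4, the preparation of arylzinc reagent 9 from 8, is a one-step branch that feeds steps 5 and 12.

Step 2 (key step). What may go wrong: the anisyl group at C2 shifts to C3 in place of the ring A carbon (isoflavone pathway), the iodane is lost by elimination (flavone pathway), or the configuration at C2 erodes through acid-induced reversible opening of the benzylic C2–O1 bond, which the para methoxy group facilitates. Fallback, from 3 back to 6: the ring is contracted by a Wolff rearrangement, in which only the substituent on the carbonyl carbon, the ring A carbon, can migrate. The lithium enolate of 3 (LiN(SiMe3)2, THF, −78 °C, kept cold so that the ring phenoxide is not expelled from C2) is acylated with 2,2,2-trifluoroethyl trifluoroacetate to (2R)-6-bromo-2-(4-methoxyphenyl)-3-(trifluoroacetyl)chroman-4-one F1. Diazo transfer with methanesulfonyl azide and Et3N, with loss of the trifluoroacetyl group, gives (2S)-6-bromo-3-diazo-2-(4-methoxyphenyl)chroman-4-one F2 (same spatial arrangement at C2; only the descriptor changes). Irradiation of this cyclic, s-cis-locked diazo ketone in methanol gives the ketene and from it ester 6. Any cis ester would be equilibrated to trans with DBU, and C3 is erased in step 5 in any case.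

Step 10. What may go wrong: the substituent peri to the carbonyl group slows ketalisation, so that the oxidant meets the enol ether without the ketal and the reaction diverts to dehydrogenation or anisyl shift; the larger number of electron-rich rings also raises the chance of oxidation elsewhere. Fallback, from 16 back to 18, by the same diazo-transfer and Wolff sequence: trifluoroacetylation of the lithium enolate gives (2R)-5-[(2R,3R)-5-bromo-2-(4-methoxyphenyl)-2,3-dihydrobenzofuran-3-yl]-7-methoxy-2-(4-methoxyphenyl)-3-(trifluoroacetyl)chroman-4-one F5. Diazo transfer gives (2S)-5-[(2R,3R)-5-bromo-2-(4-methoxyphenyl)-2,3-dihydrobenzofuran-3-yl]-3-diazo-7-methoxy-2-(4-methoxyphenyl)chroman-4-one F6, and photolysis in methanol gives 18.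

Step 6. What may go wrong: acylation at the position between the two methoxy groups, driven by the bulk of the branched C3 substituent, or Lewis-acid opening of the dihydrofuran with loss of material. Fallback, from 11 back to 12: Vilsmeier–Haack formylation (POCl3, DMF), a weaker and more para-selective electrophile that needs no metal halide, should give 2-[(2R,3R)-5-bromo-2-(4-methoxyphenyl)-2,3-dihydrobenzofuran-3-yl]-4,6-dimethoxybenzaldehyde F3. Addition of MeMgBr gives 1-{2-[(2R,3R)-5-bromo-2-(4-methoxyphenyl)-2,3-dihydrobenzofuran-3-yl]-4,6-dimethoxyphenyl}ethan-1-ol F4 (carbinol configuration immaterial), and Dess–Martin oxidation gives 12.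

Step 12. What may go wrong: the C3' radical is flanked by the C4' substituent; slow capture by the aryl–iron species would lead to reduction, dimerisation or loss of hydrogen to the benzofuran, and capture syn to the C2' anisyl group would erode the trans selectivity. Fallback, from 19 back to 21: direct metallaphotoredox decarboxylative arylation of the free acid with 1-iodo-3,5-dimethoxybenzene (Ir[dF(CF3)ppy]2(dtbbpy)PF6, NiCl2·glyme, 4,4'-di-tert-butyl-2,2'-bipyridine, Cs2CO3, DMF, blue light). Here the radical is formed by oxidation of the carboxylate and meets an aryl–nickel halide complex. The aryl iodide is chosen so that nickel inserts there and not into the ring A bromide. No new isolated compound arises (entry F0).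

Step 14. What may go wrong: Lewis-acid activation of the formyl group, leading to Friedel–Crafts condensation with the resorcinol rings as they are unmasked; incomplete cleavage of the five ethers; or trapping of an opened C2–O bond other than by reclosure. Fallback, from 21 back to 23, with the order of events changed so that the aldehyde never meets the boron halide: BBr3 on 21 gives 5-{(2R,3R)-4-[(2R,3R)-5-bromo-2-(4-hydroxyphenyl)-2,3-dihydrobenzofuran-3-yl]-6-hydroxy-2-(4-hydroxyphenyl)-2,3-dihydrobenzofuran-3-yl}benzene-1,3-diol F7. Silylation (t-BuMe2SiCl, imidazole, DMF) gives its pentakis(tert-butyldimethylsilyl) ether F8. Bromine–lithium exchange and DMF give the silylated aldehyde F9, that is the pentakis(tert-butyldimethylsilyl) ether of 23, and Bu4NF buffered with AcOH releases 23.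

## Further compounds

F1 | step 2 | (2R)-6-bromo-2-(4-methoxyphenyl)-3-(trifluoroacetyl)chroman-4-one (C3 unassigned, enolised) | O=C1C(C(=O)C(F)(F)F)[C@H](c2ccc(OC)cc2)Oc2ccc(Br)cc21
F2 | step 2 | (2S)-6-bromo-3-diazo-2-(4-methoxyphenyl)chroman-4-one | O=C1C(=[N+]=[N-])[C@H](c2ccc(OC)cc2)Oc2ccc(Br)cc21
F3 | step 6 | 2-[(2R,3R)-5-bromo-2-(4-methoxyphenyl)-2,3-dihydrobenzofuran-3-yl]-4,6-dimethoxybenzaldehyde | Brc1ccc2c(c1)[C@@H](c1cc(OC)cc(OC)c1C=O)[C@H](c1ccc(OC)cc1)O2
F4 | step 6 | 1-{2-[(2R,3R)-5-bromo-2-(4-methoxyphenyl)-2,3-dihydrobenzofuran-3-yl]-4,6-dimethoxyphenyl}ethan-1-ol (carbinol centre unassigned) | Brc1ccc2c(c1)[C@@H](c1cc(OC)cc(OC)c1C(C)O)[C@H](c1ccc(OC)cc1)O2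
F5 | step 10 | (2R)-5-[(2R,3R)-5-bromo-2-(4-methoxyphenyl)-2,3-dihydrobenzofuran-3-yl]-7-methoxy-2-(4-methoxyphenyl)-3-(trifluoroacetyl)chroman-4-one (C3 unassigned, enolised) | Brc1ccc2c(c1)[C@@H](c1cc(OC)cc3O[C@@H](c4ccc(OC)cc4)C(C(=O)C(F)(F)F)C(=O)c13)[C@H](c1ccc(OC)cc1)O2
F6 | step 10 | (2S)-5-[(2R,3R)-5-bromo-2-(4-methoxyphenyl)-2,3-dihydrobenzofuran-3-yl]-3-diazo-7-methoxy-2-(4-methoxyphenyl)chroman-4-one | Brc1ccc2c(c1)[C@@H](c1cc(OC)cc3O[C@@H](c4ccc(OC)cc4)C(=[N+]=[N-])C(=O)c13)[C@H](c1ccc(OC)cc1)O2
F0 | step 12 | none | none
F7 | step 14 | 5-{(2R,3R)-4-[(2R,3R)-5-bromo-2-(4-hydroxyphenyl)-2,3-dihydrobenzofuran-3-yl]-6-hydroxy-2-(4-hydroxyphenyl)-2,3-dihydrobenzofuran-3-yl}benzene-1,3-diol | Brc1ccc2c(c1)[C@@H](c1cc(O)cc3c1[C@@H](c1cc(O)cc(O)c1)[C@H](c1ccc(O)cc1)O3)[C@H](c1ccc(O)cc1)O2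
F8 | step 14 | pentakis(tert-butyldimethylsilyl) ether of F7 | Brc1ccc2c(c1)[C@@H](c1cc(O[Si](C)(C)C(C)(C)C)cc3c1[C@@H](c1cc(O[Si](C)(C)C(C)(C)C)cc(O[Si](C)(C)C(C)(C)C)c1)[C@H](c1ccc(O[Si](C)(C)C(C)(C)C)cc1)O3)[C@H](c1ccc(O[Si](C)(C)C(C)(C)C)cc1)O2
F9 | step 14 | pentakis(tert-butyldimethylsilyl) ether of 23 | O=Cc1ccc2c(c1)[C@@H](c1cc(O[Si](C)(C)C(C)(C)C)cc3c1[C@@H](c1cc(O[Si](C)(C)C(C)(C)C)cc(O[Si](C)(C)C(C)(C)C)c1)[C@H](c1ccc(O[Si](C)(C)C(C)(C)C)cc1)O3)[C@H](c1ccc(O[Si](C)(C)C(C)(C)C)cc1)O2
A1 | alternative 1 | methyl 2-[2-(3,5-dimethoxybenzoyl)-3,5-dimethoxyphenyl]acetate | COC(=O)Cc1cc(OC)cc(OC)c1C(=O)c1cc(OC)cc(OC)c1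
A2 | alternative 1 | methyl 3-(3,5-dimethoxyphenyl)-3-oxopropanoate | COC(=O)CC(=O)c1cc(OC)cc(OC)c1
A3 | alternative 1 | 3,5-dimethoxy-2-(trimethylsilyl)phenyl trifluoromethanesulfonate | COc1cc(OC)c([Si](C)(C)C)c(OS(=O)(=O)C(F)(F)F)c1
A4 | alternative 2 | (2R,3R)-4-bromo-3-(3,5-dimethoxyphenyl)-6-methoxy-2-(4-methoxyphenyl)-2,3-dihydrobenzofuran | Brc1cc(OC)cc2c1[C@@H](c1cc(OC)cc(OC)c1)[C@H](c1ccc(OC)cc1)O2
A5 | alternative 2 | 3-bromo-2-[(3,5-dimethoxyphenyl)(4-methylbenzenesulfonyl)methyl]-5-methoxyphenol | Cc1ccc(cc1)S(=O)(=O)C(c1cc(OC)cc(OC)c1)c1c(O)cc(OC)cc1Br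
A6 | alternative 2 | (2R,5R)-1-(4-methoxybenzyl)-2,5-dimethylthiolan-1-ium trifluoromethanesulfonate | C[C@@H]1CC[C@@H](C)[S+]1Cc1ccc(OC)cc1.[O-]S(=O)(=O)C(F)(F)F
A7 | alternative 3 | (2S,3S)-3-(2-bromo-3,5-dimethoxyphenyl)-5-(1,3-dioxolan-2-yl)-2-(4-methoxyphenyl)-2,3-dihydrobenzofuran (cis; C3 arranged as in the target) | O1CCOC1c1ccc2c(c1)[C@@H](c1cc(OC)cc(OC)c1Br)[C@@H](c1ccc(OC)cc1)O2
A8 | alternative 3 | 2-{3-[(2-bromo-3,5-dimethoxyphenyl)(diazo)methyl]-4-[(4-methoxybenzyl)oxy]phenyl}-1,3-dioxolane | [N-]=[N+]=C(c1cc(C2OCCO2)ccc1OCc1ccc(OC)cc1)c1cc(OC)cc(OC)c1Br
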